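**Strategy.** Agehoustin F is disconnected at the C4–C4a bond. The key step exploits the fact that ring B, its 2'-oxygen and C2–C3–C4 of ring C map onto a 6,7-dimethoxycoumarin (lactone oxygen = O2', lactone carbonyl = C4), while ring A derives from symmetric 4,5,6-trimethoxyresorcinol, whose lone ring CH (future C4a) sits between the oxygens destined to be O1 and 5-OH. Strong acid should open the lactone of a 4-aryloxycoumarin and deliver its acyl carbon to that CH, closing ring C and unmasking the 2'-OH in one isomerization. The precursor is 6,7-dimethoxycoumarin bearing a 5-hydroxy-2,3,4-trimethoxyphenoxy group at C4.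

Key step: step 6

Remark: the target has no stereocentre and no stable axis, so no step has to set configuration. Cation 12 is written without its counter-ion and without alkene geometry, because its C3–C4 bond is expected to rotate under the acid.

Step 1
Reactants: 1 1,2,3-trimethoxybenzene
Product: 2 1,5-dibromo-2,3,4-trimethoxybenzene
Conditions: NBS (2.2 equiv), MeCN, rt then 60 °C
Reagents that add atoms: N-bromosuccinimide, O=C1CCC(=O)N1Br
Why: Electrophilic aromatic bromination; each outer methoxy group directs para, so the two bromines should enter C4 and C6, while C5, para only to the twisted central methoxy group, should stay free.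

Step 2
Reactants: 2 1,5-dibromo-2,3,4-trimethoxybenzene
Product: 5 4,5,6-trimethoxybenzene-1,3-diol, via 1,5-dilithio-2,3,4-trimethoxybenzene 3 (not isolated), via tetramethyl (4,5,6-trimethoxy-1,3-phenylene)diboronate 4 (not isolated)
Conditions: t-BuLi (4.4 equiv), THF, −78 °C; B(OMe)3 (3 equiv), −78 °C to rt; AcOH, 30% H2O2, 0 °C to rt
Reagents that add atoms: hydrogen peroxide, OO (both new hydroxyl oxygens of 5); tert-butyllithium, [Li]C(C)(C)C (lithium of 3 only); trimethyl borate, COB(OC)OC (boron and its methoxy groups in 4 only)
Why: Double bromine–lithium exchange (two t-BuLi per bromine makes it irreversible, and each C–Li is flanked by a coordinating methoxy group), borate trapping and peroxide oxidation of the C–B bonds with 1,2-aryl shift from boron to oxygen are all standard, and the acetic acid medium keeps the electron-rich diol from meeting base and oxidant together.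

Step 3
Reactants: 6 3,4-dimethoxyphenol; 7 Meldrum's acid
Product: 9 4-hydroxy-6,7-dimethoxycoumarin, via 3-(3,4-dimethoxyphenoxy)-3-oxopropanoic acid 8 (not isolated)
Conditions: neat, 95 °C (acetone distilled off); then P2O5/MeSO3H (1:10 w/w), 70 °C; H2O
Reagents that add atoms: none
Why: The phenol should open Meldrum's acid with loss of acetone to the aryl hydrogen malonate, whose acid Eaton's reagent turns into an acylium ion that closes by intramolecular Friedel–Crafts acylation at the unhindered ortho carbon para to the 3-methoxy group, a known route to 4-hydroxycoumarins.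

Step 4
Reactants: 9 4-hydroxy-6,7-dimethoxycoumarin
Product: 10 4-chloro-6,7-dimethoxycoumarin
Conditions: POCl3 (3 equiv), Et3N (1.2 equiv), MeCN, 80 °C; ice/H2O
Reagents that add atoms: phosphoryl chloride, O=P(Cl)(Cl)Cl
Why: The 4-hydroxycoumarin is a vinylogous carboxylic acid, so POCl3 should phosphorylate the enol oxygen and chloride should replace it by addition–elimination, the standard deoxychlorination to 4-chlorocoumarins.

Step 5
Reactants: 10 4-chloro-6,7-dimethoxycoumarin; 5 4,5,6-trimethoxybenzene-1,3-diol
Product: 11 4-(5-hydroxy-2,3,4-trimethoxyphenoxy)-6,7-dimethoxycoumarin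
Conditions: 5 (3 equiv), K2CO3 (1.2 equiv), degassed MeCN, 60 °C, Ar; excess 5 recovered
Reagents that add atoms: none
Why: C4 of 10 is the β-carbon of a vinylogous acid chloride, so the phenoxide should add and expel chloride (addition–elimination O-arylation, known for 4-chlorocoumarins with phenols), and the excess of symmetric diol with limited base should confine the reaction to one of its two equivalent hydroxyl groups.

Step 6
Reactants: 11 4-(5-hydroxy-2,3,4-trimethoxyphenoxy)-6,7-dimethoxycoumarin
Product: 13 Agehoustin F, via β-aryloxycinnamoyl acylium ion 12 (not isolated)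
Conditions: P2O5/MeSO3H (1:10 w/w), 0.02 M, 60 to 80 °C, Ar; then ice/H2O
Reagents that add atoms: none
Why: Proposed new method: the strongly acidic, dehydrating medium should protonate the lactone ring oxygen of 11 and ionize the acyl–oxygen bond, as in the first stage of a Fries rearrangement, giving acylium ion 12, which is stabilised in its ketene–oxocarbenium form by the ether oxygen and by the 2-hydroxy-4,5-dimethoxyphenyl group on the same carbon; this delocalisation lowers the C3–C4 bond order, so the acylium carbon can swing from the ring B side to the ring A side. The closest known reaction types are the Ruhemann flavone synthesis (acid cyclisation of β-aryloxycinnamic acids through the same kind of cation) and the Fries rearrangement of aryl esters and dihydrocoumarins in strong acid. Ring C closes by intramolecular Friedel–Crafts acylation through a six-membered transition state (6-exo attack on the acylium carbon) at the only CH of ring A, forming C4–C4a, while the former coumarin pyranone stays open and leaves the 2'-OH free. No stereocentre is created, so no control element is needed. The step needs six-membered closure onto ring A in preference to five-membered indenone closure at C6' of ring B and to intermolecular acylation; the ring A carbon has oxygen at both ortho positions and at the para position, the ring B site has a single ortho methoxy group and would give a strained indenone, and high dilution disfavours bimolecular paths. Reclosure to 11 is degenerate, whereas the flavone, an aryl ketone with a hydrogen bond from 5-OH to the C4 carbonyl and an aromatic 4-hydroxyflavylium ion in the acid, should be the thermodynamic sink.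

**Compound list**

1 | 1,2,3-trimethoxybenzene | COc1cccc(OC)c1OC | starting material
2 | 1,5-dibromo-2,3,4-trimethoxybenzene | COc1c(Br)cc(Br)c(OC)c1OC | intermediate
3 | 1,5-dilithio-2,3,4-trimethoxybenzene (formed in the flask, not isolated) | [Li]c1cc([Li])c(OC)c(OC)c1OC | intermediate
4 | tetramethyl (4,5,6-trimethoxy-1,3-phenylene)diboronate (formed in the flask on acidifying the borate complex, not isolated) | COB(OC)c1cc(B(OC)OC)c(OC)c(OC)c1OC | intermediate
5 | 4,5,6-trimethoxybenzene-1,3-diol | COc1c(O)cc(O)c(OC)c1OC | intermediate
6 | 3,4-dimethoxyphenol | COc1ccc(O)cc1OC | starting material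
7 | Meldrum's acid (2,2-dimethyl-1,3-dioxane-4,6-dione) | CC1(C)OC(=O)CC(=O)O1 | starting material
8 | 3-(3,4-dimethoxyphenoxy)-3-oxopropanoic acid (formed in the flask, not isolated) | COc1ccc(OC(=O)CC(=O)O)cc1OC | intermediate
9 | 4-hydroxy-6,7-dimethoxycoumarin (4-hydroxy-6,7-dimethoxy-2H-chromen-2-one) | COc1cc2oc(=O)cc(O)c2cc1OC | intermediate
10 | 4-chloro-6,7-dimethoxycoumarin | COc1cc2oc(=O)cc(Cl)c2cc1OC | intermediate
11 | 4-(5-hydroxy-2,3,4-trimethoxyphenoxy)-6,7-dimethoxycoumarin | COc1cc2oc(=O)cc(Oc3cc(O)c(OC)c(OC)c3OC)c2cc1OC | intermediate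
12 | 3-(2-hydroxy-4,5-dimethoxyphenyl)-3-(5-hydroxy-2,3,4-trimethoxyphenoxy)prop-2-enoyl cation (acylium ion, alkene geometry not fixed; formed in the flask, not isolated) | COc1cc(O)c(cc1OC)C(Oc1cc(O)c(OC)c(OC)c1OC)=CC#[O+] | intermediate
13 | Agehoustin F (5-hydroxy-2-(2-hydroxy-4,5-dimethoxyphenyl)-6,7,8-trimethoxy-4H-chromen-4-one) | COc1cc(O)c(-c2cc(=O)c3c(O)c(OC)c(OC)c(OC)c3o2)cc1OC | target

**Count.** Total: 6 steps (steps 2 and 3 are telescoped one-pot sequences). Longest linear sequence: 4 steps (steps 1, 2, 5, 6, or steps 3, 4, 5, 6).

**Steps most likely to fail**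

1. Step 6. The lactone may stay closed as its carbonyl-protonated benzopyrylium form and never ionize. The aryl vinyl ether may instead be cleaved by adventitious water or by aryloxy transfer. Intermolecular acylation or acid-induced O-demethylation may outrun ring closure. Fallback by known chemistry, from diol 5 back to 13: Friedel–Crafts C-acetylation of 5 at its only ring CH (AcOH, BF3·OEt2, 80 °C) should give 1-(2,6-dihydroxy-3,4,5-trimethoxyphenyl)ethan-1-one F1. Commercial 2-hydroxy-4,5-dimethoxybenzaldehyde is benzylated (BnBr, K2CO3, DMF) to 2-(benzyloxy)-4,5-dimethoxybenzaldehyde F2. Claisen–Schmidt condensation of F1 with F2 (KOH, EtOH, rt) should give (E)-3-[2-(benzyloxy)-4,5-dimethoxyphenyl]-1-(2,6-dihydroxy-3,4,5-trimethoxyphenyl)prop-2-en-1-one F3. Oxidative cyclisation (catalytic I2, DMSO, 120 °C) should close ring C to 2-[2-(benzyloxy)-4,5-dimethoxyphenyl]-5-hydroxy-6,7,8-trimethoxy-4H-chromen-4-one F4; either ortho hydroxyl of symmetric ring A gives the same flavone. Hydrogenolysis (H2, Pd/C, EtOAc, rt) then frees the 2'-OH to give 13.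

2. Step 5. Mono-selectivity may be lost through a second O-arylation of the remaining phenol, C-arylation may compete at the doubly activated ring CH of the diol, and the electron-rich phenoxide may oxidise in air. Fallback from 2 and 10 back to 11, desymmetrising before the ether is made: single bromine–lithium exchange of 2 (n-BuLi, 1.0 equiv, THF, −78 °C), B(OMe)3, then AcOH/H2O2 should give 5-bromo-2,3,4-trimethoxyphenol F5, which has one hydroxyl only. O-arylation with 10 (K2CO3, MeCN, 60 °C) should give 4-(5-bromo-2,3,4-trimethoxyphenoxy)-6,7-dimethoxycoumarin F6. Miyaura borylation (B2pin2, PdCl2(dppf), KOAc, dioxane, 90 °C) should give 6,7-dimethoxy-4-[2,3,4-trimethoxy-5-(4,4,5,5-tetramethyl-1,3,2-dioxaborolan-2-yl)phenoxy]coumarin F7. Oxidation of its C–B bond (H2O2, AcOH/THF, 0 °C) returns to 11.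

3. Step 2. The second bromine–lithium exchange may stay incomplete or the dilithio species may be protonated, giving mono-functionalised material, and the very electron-rich diol may be over-oxidised by peroxide. Fallback from 2 back to 5, replacing organolithium chemistry by catalysis: double Miyaura borylation of 2 (B2pin2, PdCl2(dppf), KOAc, dioxane, 90 °C) should give 2,2'-(4,5,6-trimethoxy-1,3-phenylene)bis(4,4,5,5-tetramethyl-1,3,2-dioxaborolane) F8. Oxidation with trimethylamine N-oxide (THF, rt) and aqueous work-up, which does not attack phenols, then gives 5.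

**Further compounds**

F1 | step 6 | 1-(2,6-dihydroxy-3,4,5-trimethoxyphenyl)ethan-1-one | CC(=O)c1c(O)c(OC)c(OC)c(OC)c1O
F2 | step 6 | 2-(benzyloxy)-4,5-dimethoxybenzaldehyde | COc1cc(OCc2ccccc2)c(C=O)cc1OC
F3 | step 6 | (E)-3-[2-(benzyloxy)-4,5-dimethoxyphenyl]-1-(2,6-dihydroxy-3,4,5-trimethoxyphenyl)prop-2-en-1-one | COc1cc(OCc2ccccc2)c(/C=C/C(=O)c2c(O)c(OC)c(OC)c(OC)c2O)cc1OC
F4 | step 6 | 2-[2-(benzyloxy)-4,5-dimethoxyphenyl]-5-hydroxy-6,7,8-trimethoxy-4H-chromen-4-one | COc1cc(OCc2ccccc2)c(-c2cc(=O)c3c(O)c(OC)c(OC)c(OC)c3o2)cc1OC
F5 | step 5 | 5-bromo-2,3,4-trimethoxyphenol | COc1c(O)cc(Br)c(OC)c1OC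
F6 | step 5 | 4-(5-bromo-2,3,4-trimethoxyphenoxy)-6,7-dimethoxycoumarin | COc1cc2oc(=O)cc(Oc3cc(Br)c(OC)c(OC)c3OC)c2cc1OC
F7 | step 5 | 6,7-dimethoxy-4-[2,3,4-trimethoxy-5-(4,4,5,5-tetramethyl-1,3,2-dioxaborolan-2-yl)phenoxy]coumarin | COc1cc2oc(=O)cc(Oc3cc(B4OC(C)(C)C(C)(C)O4)c(OC)c(OC)c3OC)c2cc1OC
F8 | step 2 | 2,2'-(4,5,6-trimethoxy-1,3-phenylene)bis(4,4,5,5-tetramethyl-1,3,2-dioxaborolane) | COc1c(B2OC(C)(C)C(C)(C)O2)cc(B2OC(C)(C)C(C)(C)O2)c(OC)c1OC
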